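With ring B numbered from the C1 carbonyl through the bridge-bearing C2 to the acetyl-bearing C6, the disconnection cuts C2–C3 and C1–C6. The quaternary C4, flanked by the oxygenated carbons C3 and C5, is read as C2 of a mirror-symmetric 2-geranyl-2-methylcyclobutane-1,3-dione whose CH2 becomes C6, while C1–C2, carrying an oxygen and the methylene bridge to ring A, is read as an ethoxyalkyne. Zerovalent nickel with a chiral ligand should insert the alkyne into one of the two enantiotopic acyl–CH2 bonds: one operation joins the two halves, expands the four-membered ring to ring B and sets the only stereocentre. The precursors are that dione and a tris-MOM-protected ring A ketone bearing a 3-ethoxyprop-2-ynyl arm.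

Key step: step 11

**Remarks on the chemistry**

- Tautomer and descriptors: the target is taken as the triketone tautomer drawn, with C4 as its only stereocentre (R). In 22–24 the sequence rule ranks C3 above C5, so the same spatial arrangement is called S there; nothing is inverted between 24 and 25.
- Ligand: the sense of induction of the nickel–phosphoramidite catalyst cannot be derived from precedent. The enantiomer of the ligand that delivers the drawn configuration is fixed in a test run.
- Ketone and organometallics: the butyryl ketone enters only after the last aryllithium step. The ynol ether is then attached as a zinc acetylide under palladium catalysis, because a lithium acetylide would attack or enolise that ketone.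
- Heat: ring B of 22 and 23 is, in its enol form, a cyclohexadienone with an allylic (geranyl) group on its sp3 carbon. Such dienones can undergo Cope rearrangement and aromatise on heating, so the enol ether is cleaved by cold dilute acid and not by hot nucleophilic dealkylation.
- Acidity of the dione: 9 cannot be made non-acidic without losing the mirror symmetry that the desymmetrisation needs (any enol derivative or mono-acetal is chiral and racemic). It is therefore used as such, and the hazard is met by the conditions of step 11.

**Route**

Step 1
Reactants: 1 propanoic acid; 2 geranyl bromide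
Product: 4 (4E)-2,5,9-trimethyldeca-4,8-dienoic acid (racemic), via dilithium propanoate enediolate 3 (not isolated)
Conditions: LiN(i-Pr)2 (2.1 equiv), THF, −78 to 0 °C; then 2, −78 °C to rt; aq. HCl work-up
Reagents that add atoms: none
Why: Alkylation of a carboxylic acid dianion with a primary allylic bromide is a standard SN2 process at the CH2 terminus that leaves the E alkene untouched; the new stereocentre is racemic and is erased at the ketene stage.

Step 2
Reactants: 4 (4E)-2,5,9-trimethyldeca-4,8-dienoic acid
Product: 5 (4E)-2,5,9-trimethyldeca-4,8-dienoyl chloride (racemic)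
Conditions: (COCl)2, DMF (cat.), CH2Cl2, 0 °C to rt
Reagents that add atoms: oxalyl chloride, O=C(Cl)C(Cl)=O
Why: Acid chloride formation with oxalyl chloride under Vilsmeier catalysis is neutral and cold enough for the two trisubstituted alkenes.

Step 3
Reactants: 5 (4E)-2,5,9-trimethyldeca-4,8-dienoyl chloride; 6 ethoxyacetylene
Product: 8 3-ethoxy-4-geranyl-4-methylcyclobut-2-en-1-one (racemic), via methyl(geranyl)ketene 7 (not isolated)
Conditions: 6 (2 equiv), Et3N (1.5 equiv), Et2O, 0 °C to rt
Reagents that add atoms: none
Why: Dehydrochlorination gives ketene 7, which enters the established thermal (2+2) cycloaddition of ketenes with ethoxyacetylene, the ketene carbonyl carbon bonding to the unsubstituted alkyne carbon to give the 3-ethoxycyclobutenone; its stereocentre is racemic and becomes prochiral in step 4.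

Step 4
Reactants: 8 3-ethoxy-4-geranyl-4-methylcyclobut-2-en-1-one
Product: 9 2-geranyl-2-methylcyclobutane-1,3-dione (achiral)
Conditions: 1 M aq. HCl, THF, 0 °C to rt; used fresh and dry
Reagents that add atoms: water, O
Why: Acid hydrolysis of the vinylogous ester is the standard conversion of 3-alkoxycyclobutenones into cyclobutane-1,3-diones, and it turns the racemic ring carbon of 8 into the prochiral C2 of the mirror-symmetric dione.

Step 5
Reactants: 10 phloroglucinol
Product: 11 1,3,5-tris(methoxymethoxy)benzene
Conditions: MOMCl (3.6 equiv), i-Pr2NEt, CH2Cl2–DMF, 0 °C to rt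
Reagents that add atoms: chloromethyl methyl ether, COCCl
Why: Base-mediated O-alkylation (Williamson-type) of all three phenols gives the symmetric tris-acetal whose oxygen atoms direct the later lithiations.

Step 6
Reactants: 11 1,3,5-tris(methoxymethoxy)benzene
Product: 13 1,3,5-tris(methoxymethoxy)-2-(3-methylbut-2-enyl)benzene, via 2,4,6-tris(methoxymethoxy)phenyllithium 12 (not isolated)
Conditions: n-BuLi, THF, 0 °C; then CuI (10 mol%), prenyl bromide, −78 °C to rt
Reagents that add atoms: prenyl bromide (1-bromo-3-methylbut-2-ene), CC(C)=CCBr
Why: Directed ortho-metalation between two OMOM groups (all three ring positions are equivalent) followed by copper-assisted SN2 allylation of the aryllithium.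

Step 7
Reactants: 13 1,3,5-tris(methoxymethoxy)-2-(3-methylbut-2-enyl)benzene
Product: 15 [2,4,6-tris(methoxymethoxy)-3-(3-methylbut-2-enyl)phenyl]methanol, via prenylated aryllithium 14 (not isolated)
Conditions: n-BuLi, THF, 0 °C; then (CH2O)n, −78 °C to rt
Reagents that add atoms: formaldehyde (as paraformaldehyde), C=O
Why: A second directed ortho-metalation at one of the two equivalent C–H positions flanked by OMOM groups, then 1,2-addition of the aryllithium to formaldehyde (hydroxymethylation).

Step 8
Reactants: 15 [2,4,6-tris(methoxymethoxy)-3-(3-methylbut-2-enyl)phenyl]methanol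
Product: 17 1-[3-(hydroxymethyl)-2,4,6-tris(methoxymethoxy)-5-(3-methylbut-2-enyl)phenyl]butan-1-one, via dilithiated benzylic alkoxide 16 (not isolated)
Conditions: n-BuLi (2.2 equiv), THF, −20 to 0 °C; then N-methoxy-N-methylbutanamide, −78 to 0 °C
Reagents that add atoms: N-methoxy-N-methylbutanamide, CCCC(=O)N(C)OC
Why: After O-deprotonation the last ring C–H, again between two OMOM groups, is lithiated (directed ortho-metalation) and acylated by the Weinreb amide, whose chelated tetrahedral adduct prevents over-addition.

Step 9
Reactants: 17 1-[3-(hydroxymethyl)-2,4,6-tris(methoxymethoxy)-5-(3-methylbut-2-enyl)phenyl]butan-1-one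
Product: 18 1-[3-(bromomethyl)-2,4,6-tris(methoxymethoxy)-5-(3-methylbut-2-enyl)phenyl]butan-1-one
Conditions: CBr4, PPh3, 2,6-lutidine, CH2Cl2, −20 to 0 °C; used at once
Reagents that add atoms: tetrabromomethane, BrC(Br)(Br)Br
Why: Appel bromination converts the primary benzylic alcohol under neutral, buffered conditions that spare the MOM acetals, and the ring ketone tempers ionisation of the electron-rich benzylic bromide.

Step 10
Reactants: 18 benzylic bromide; 6 ethoxyacetylene
Product: 21 ring A ethoxyalkyne 1-[3-(3-ethoxyprop-2-ynyl)-2,4,6-tris(methoxymethoxy)-5-(3-methylbut-2-enyl)phenyl]butan-1-one, via lithium ethoxyacetylide 19 (not isolated), via bromo(ethoxyethynyl)zinc 20 (not isolated)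
Conditions: 6, n-BuLi, THF, −78 °C; ZnBr2, −78 to 0 °C; then 18, PdCl2(DPEphos) (5 mol%), THF, 0 °C to rt
Reagents that add atoms: none
Why: Negishi coupling of an alkynylzinc halide with a benzylic bromide forms the sp3–sp bond, and the zinc acetylide neither adds to nor enolises the butyryl ketone and is not basic enough to isomerise the propargylic ether to an allene.

Step 11
Reactants: 9 2-geranyl-2-methylcyclobutane-1,3-dione; 21 ring A ethoxyalkyne
Product: 22 ring B ethyl vinylogous ester (4S) with ring A as tris-MOM ether
Conditions: Ni(cod)2 (10 mol%), BINOL N,N-bis(1-phenylethyl)phosphoramidite (12 mol%; diastereomer with the axis unlike both benzylic centres, as the enantiomer that gives the (4S) product), toluene, 0 °C to rt, 9 added slowly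
Reagents that add atoms: none
Why: Proposed new method: zerovalent nickel carrying one chiral phosphoramidite binds the ynol ether and one ketone of 9 and undergoes oxidative cyclisation to a spiro oxanickelacyclopentene of divalent nickel, in which the benzylated alkyne carbon is bonded to the former carbonyl carbon (C3) and the ethoxy-bearing carbon to nickel; β-carbon elimination of the ring CH2 (C6) then releases the strain of the four-membered ring to give a seven-membered nickelacycle that is also a nickel enolate, and reductive elimination forms C1–C6 and returns zerovalent nickel. The closest known reaction type is the Ni(cod)2/phosphine-catalysed intermolecular insertion of internal alkynes into cyclobutanones to give cyclohex-2-enones, which covers neither a 1,3-dione with an acidic CH2 nor a choice between enantiotopic carbonyls. Ring B is closed by insertion of two carbons into a ring bond, a formal (4+2) ring expansion, and not by cyclisation of an open chain. The C4 stereocentre is set by the ligand alone, which decides which of the two enantiotopic carbonyl groups enters the nickelacycle; no bond to C4 is made or broken, and the face of approach is irrelevant because the spiro carbon returns to sp2. Regiochemistry follows from the polarisation of the ynol ether (nucleophilic benzylated carbon to the carbonyl carbon, oxygen-bearing carbon to nickel), the hindered and unstrained butyryl ketone between two OMOM groups should not compete, and β-carbon elimination towards C4 in place of C6 would give an enol-ether isomer that converges on the same trione 23 in step 12. The main hazard, proton transfer from 9 or from the enolisable product to the acid-labile ynol ether and to nickel, is met by toluene (in which 9 should stay largely in the diketo form), by a temperature at or below ambient, and by a low standing concentration of 9.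

Step 12
Reactants: 22 ring B ethyl vinylogous ester
Product: 23 ring B trione (4S; drawn as its C1 enol) with ring A as tris-MOM ether
Conditions: 0.5 M aq. HCl, THF, 0 °C to rt, stopped at full conversion
Reagents that add atoms: water, O
Why: Acid hydrolysis of a β-alkoxy enone (vinylogous ester) is far faster than hydrolysis of aryl formaldehyde acetals, so cold dilute acid should free the C1 oxygen while the MOM ethers stay and the quaternary C4 is untouched.

Step 13
Reactants: 23 ring B trione
Product: 25 tris-MOM ether of the target (4R), via ring B enol acetate 24 (not isolated)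
Conditions: Ac2O (1.1 equiv), Et3N (2.5 equiv), CH2Cl2, 0 °C; then DMAP (0.3 equiv), rt; cold aq. NaH2PO4 work-up
Reagents that add atoms: acetic anhydride, CC(=O)OC(C)=O
Why: O-acetylation of the cyclic β-triketone followed by DMAP-mediated O-to-C acyl migration, the standard route to 2-acylcyclohexane-1,3-diones, delivers acetyl to C6 because only there does the product remain an enolisable, strongly acidic tricarbonyl (C2 carries the benzyl group and acylation there is reversible).

Step 14
Reactants: 25 tris-MOM ether of the target
Product: 26 target CNP0227753.1 (4R)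
Conditions: HCl (1.25 M in MeOH), rt, stopped at conversion
Reagents that add atoms: none
Why: Acid-catalysed acetal exchange with methanol (MOM cleavage) at room temperature removes the three protecting groups under conditions mild enough to avoid chroman formation from the ortho-prenyl phenol, and the non-enolisable C4 cannot epimerise.

**Compound list**

1 | propanoic acid | CCC(=O)O | starting material
2 | geranyl bromide, (2E)-1-bromo-3,7-dimethylocta-2,6-diene | CC(C)=CCC/C(C)=C/CBr | starting material
3 | dilithium enediolate of propanoic acid | CC=C(O[Li])O[Li] | intermediate (not isolated)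
4 | (4E)-2,5,9-trimethyldeca-4,8-dienoic acid, racemic at C2 | CC(C/C=C(\C)CCC=C(C)C)C(=O)O | intermediate
5 | (4E)-2,5,9-trimethyldeca-4,8-dienoyl chloride, racemic | CC(C/C=C(\C)CCC=C(C)C)C(Cl)=O | intermediate
6 | ethoxyacetylene | CCOC#C | starting material
7 | methyl(geranyl)ketene, (4E)-2,5,9-trimethyldeca-1,4,8-trien-1-one | CC(C/C=C(\C)CCC=C(C)C)=C=O | intermediate (not isolated)
8 | 3-ethoxy-4-[(2E)-3,7-dimethylocta-2,6-dienyl]-4-methylcyclobut-2-en-1-one, racemic | CCOC1=CC(=O)C1(C)C/C=C(\C)CCC=C(C)C | intermediate
9 | 2-[(2E)-3,7-dimethylocta-2,6-dienyl]-2-methylcyclobutane-1,3-dione, achiral | CC1(C/C=C(\C)CCC=C(C)C)C(=O)CC1=O | intermediate (key-step precursor)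
10 | phloroglucinol | Oc1cc(O)cc(O)c1 | starting material
11 | 1,3,5-tris(methoxymethoxy)benzene | COCOc1cc(OCOC)cc(OCOC)c1 | intermediate
12 | [2,4,6-tris(methoxymethoxy)phenyl]lithium | [Li]c1c(OCOC)cc(OCOC)cc1OCOC | intermediate (not isolated)
13 | 1,3,5-tris(methoxymethoxy)-2-(3-methylbut-2-enyl)benzene | COCOc1cc(OCOC)c(CC=C(C)C)c(OCOC)c1 | intermediate
14 | [2,4,6-tris(methoxymethoxy)-3-(3-methylbut-2-enyl)phenyl]lithium | [Li]c1c(OCOC)cc(OCOC)c(CC=C(C)C)c1OCOC | intermediate (not isolated)
15 | [2,4,6-tris(methoxymethoxy)-3-(3-methylbut-2-enyl)phenyl]methanol | OCc1c(OCOC)cc(OCOC)c(CC=C(C)C)c1OCOC | intermediate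
16 | lithium [3-lithio-2,4,6-tris(methoxymethoxy)-5-(3-methylbut-2-enyl)phenyl]methanolate | [Li]OCc1c(OCOC)c([Li])c(OCOC)c(CC=C(C)C)c1OCOC | intermediate (not isolated)
17 | 1-[3-(hydroxymethyl)-2,4,6-tris(methoxymethoxy)-5-(3-methylbut-2-enyl)phenyl]butan-1-one | CCCC(=O)c1c(OCOC)c(CO)c(OCOC)c(CC=C(C)C)c1OCOC | intermediate
18 | 1-[3-(bromomethyl)-2,4,6-tris(methoxymethoxy)-5-(3-methylbut-2-enyl)phenyl]butan-1-one | CCCC(=O)c1c(OCOC)c(CBr)c(OCOC)c(CC=C(C)C)c1OCOC | intermediate
19 | lithium ethoxyacetylide | CCOC#C[Li] | intermediate (not isolated)
20 | bromo(ethoxyethynyl)zinc | CCOC#C[Zn]Br | intermediate (not isolated)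
21 | ring A ethoxyalkyne, 1-[3-(3-ethoxyprop-2-ynyl)-2,4,6-tris(methoxymethoxy)-5-(3-methylbut-2-enyl)phenyl]butan-1-one | CCOC#CCc1c(OCOC)c(CC=C(C)C)c(OCOC)c(C(=O)CCC)c1OCOC | intermediate (key-step precursor)
22 | ring B ethyl vinylogous ester: ring A ketone of 21 joined through CH2 to C2 of (4S)-1-ethoxy-4-geranyl-4-methylcyclohex-1-ene-3,5-dione (C6 is CH2; may exist as the C5 enol) | CCCC(=O)c1c(OCOC)c(CC=C(C)C)c(OCOC)c(CC2=C(OCC)CC(=O)[C@](C)(C/C=C(\C)CCC=C(C)C)C2=O)c1OCOC | intermediate (key-step product)
23 | ring B trione: as 22 with OH in place of OEt at C1 (4S; one enol tautomer drawn) | CCCC(=O)c1c(OCOC)c(CC=C(C)C)c(OCOC)c(CC2=C(O)CC(=O)[C@](C)(C/C=C(\C)CCC=C(C)C)C2=O)c1OCOC | intermediate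
24 | ring B enol acetate: as 23 with OAc on C1 (4S; regioisomeric enol acetates would converge) | CCCC(=O)c1c(OCOC)c(CC=C(C)C)c(OCOC)c(CC2=C(OC(C)=O)CC(=O)[C@](C)(C/C=C(\C)CCC=C(C)C)C2=O)c1OCOC | intermediate (not isolated)
25 | tris-MOM ether of the target: ring B with acetyl on C6 (4R), ring A phenols as MOM ethers | CCCC(=O)c1c(OCOC)c(CC=C(C)C)c(OCOC)c(CC2=C(O)[C@@](C)(C/C=C(\C)CCC=C(C)C)C(O)=C(C(C)=O)C2=O)c1OCOC | intermediate
26 | CNP0227753.1, (4R), E-geranyl | CCCC(=O)c1c(O)c(CC=C(C)C)c(O)c(CC2=C(O)[C@@](C)(C/C=C(\C)CCC=C(C)C)C(O)=C(C(C)=O)C2=O)c1O | target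

**Step count and risks**

Total steps: 14. Longest linear sequence: 10 steps (steps 5–14, phloroglucinol to 26); the dione branch (steps 1–4) joins at step 11.

1. Step 11 (proposed new method). What may go wrong: proton transfer from the acidic dione or the enolisable product to the ynol ether, quenching of low-valent nickel by the same acidic hydrogens, or poor discrimination of the two enantiotopic carbonyls. The fallback gives up the ring expansion and builds ring B by classical dearomatisation; it sets out from bromide 18 and geranyl bromide 2 and returns at 25. C-Benzylation of commercial 1-(2,4,6-trihydroxy-3-methylphenyl)ethan-1-one with 18 (DBU, THF, 0 °C) at its only free ring carbon should give the diarylmethane F1. Dearomatising C-geranylation with 2 (NaOMe, MeOH, 0 °C) at the methyl-bearing ring carbon, the less hindered of the two substituted positions, should give the racemic C-acetyl tris-MOM compound F2. Preparative chromatography on a chiral stationary phase then separates 25 from the unwanted S enantiomer F3.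

2. Step 10. What may go wrong: ionisation or homocoupling of the electron-rich benzylic bromide on palladium, or isomerisation of the propargylic ether to an allenyl ether. The fallback introduces the ketone last, so that plain acetylide alkylation can be used; it sets out from 15 and returns at 21. The dilithio species 16, made as in step 8, is quenched with I2 to give the iodo alcohol F4, and Appel bromination gives the iodo benzylic bromide F5. SN2 alkylation of lithium ethoxyacetylide 19 (THF–DMPU, −78 to 0 °C) gives the iodo alkyne F6. Iodine–magnesium exchange with i-PrMgCl·LiCl (THF, −20 °C) gives the arylmagnesium chloride F7, which is acylated with N-methoxy-N-methylbutanamide to give 21.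

3. Step 12. What may go wrong: loss of MOM ethers (first those ortho to the butyryl group) before hydrolysis of the enol ether is complete. The fallback gives up this selectivity; it sets out from 22 and returns at 26. Aqueous 3 M HCl in MeOH (rt to 40 °C) cleaves the enol ether and all three MOM ethers to give the deacetyl phenol-trione F8. Exhaustive acetylation (Ac2O, Et3N, DMAP, CH2Cl2) esterifies the phenols while ring B undergoes the same O-to-C migration as in step 13, giving the ring A triacetate F9. Methanolysis (K2CO3, MeOH, 0 °C) of the aryl acetates and of any enol acetate then gives 26.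

**Further compounds**

F1 | step 11 | 1-[3-[(3-acetyl-2,4,6-trihydroxy-5-methylphenyl)methyl]-2,4,6-tris(methoxymethoxy)-5-(3-methylbut-2-enyl)phenyl]butan-1-one | CCCC(=O)c1c(OCOC)c(CC=C(C)C)c(OCOC)c(Cc2c(O)c(C)c(O)c(C(C)=O)c2O)c1OCOC
F2 | step 11 | racemic form of 25 | CCCC(=O)c1c(OCOC)c(CC=C(C)C)c(OCOC)c(CC2=C(O)C(C)(C/C=C(\C)CCC=C(C)C)C(O)=C(C(C)=O)C2=O)c1OCOC
F3 | step 11 | enantiomer of 25 (4S) | CCCC(=O)c1c(OCOC)c(CC=C(C)C)c(OCOC)c(CC2=C(O)[C@](C)(C/C=C(\C)CCC=C(C)C)C(O)=C(C(C)=O)C2=O)c1OCOC
F4 | step 10 | [3-iodo-2,4,6-tris(methoxymethoxy)-5-(3-methylbut-2-enyl)phenyl]methanol | OCc1c(OCOC)c(I)c(OCOC)c(CC=C(C)C)c1OCOC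
F5 | step 10 | 1-(bromomethyl)-3-iodo-2,4,6-tris(methoxymethoxy)-5-(3-methylbut-2-enyl)benzene | BrCc1c(OCOC)c(I)c(OCOC)c(CC=C(C)C)c1OCOC
F6 | step 10 | 1-(3-ethoxyprop-2-ynyl)-3-iodo-2,4,6-tris(methoxymethoxy)-5-(3-methylbut-2-enyl)benzene | CCOC#CCc1c(OCOC)c(I)c(OCOC)c(CC=C(C)C)c1OCOC
F7 | step 10 | [3-(3-ethoxyprop-2-ynyl)-2,4,6-tris(methoxymethoxy)-5-(3-methylbut-2-enyl)phenyl]magnesium chloride | CCOC#CCc1c(OCOC)c([Mg]Cl)c(OCOC)c(CC=C(C)C)c1OCOC
F8 | step 12 | deacetyl target: ring A triphenol joined to the ring B trione (4S, C1 enol drawn) | CCCC(=O)c1c(O)c(CC=C(C)C)c(O)c(CC2=C(O)CC(=O)[C@](C)(C/C=C(\C)CCC=C(C)C)C2=O)c1O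
F9 | step 12 | ring A tri-O-acetate of the target (4R) | CCCC(=O)c1c(OC(C)=O)c(CC=C(C)C)c(OC(C)=O)c(CC2=C(O)[C@@](C)(C/C=C(\C)CCC=C(C)C)C(O)=C(C(C)=O)C2=O)c1OC(C)=O
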